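**Loss read.** 51.0% of theta's charge was not target at 80.0 min, against 10.5% on beta's plateau, the mean of its readings from 30.0 min on.

| setting | beta | theta | flask |
|---|---|---|---|
| substrate | 0.50 M | 2 M | 1.0 M |
| gas phase | 81 mM (held) | 81 mM (held) | 81 mM (held) |
| remark | run made earlier | run made earlier |  |
| time |  |  | 80 min |

| run | time / min | target / % |
|---|---|---|
| beta | 15.0 | 63 |
| beta | 30.0 | 91 |
| beta | 50.0 | 87 |
| beta | 60.0 | 91 |
| beta | 80.0 | 89 |
| theta | 6.00 | 3 |
| theta | 12.0 | 10 |
| theta | 25.0 | 17 |
| theta | 40.0 | 34 |
| theta | 80.0 | 49 |

(scatter of a reading: 2 percentage points)

1. how much target there is at 80 min, in percent of the substrate charged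
2. concentration of dissolved gas in solution at 80 min, in percent of saturation

- at the start none of the gas phase is in solution

**The clock.** Beta's first reading gave a pace of 21.0 mM min⁻¹. At that pace the flask's charge lasts 47.6 min, less than 80 min, so I reckoned the flask's end state.

**My bracket.** I call the loss the share of the charge not ending as target, one minus the selectivity. If the flask's loss simply followed the charge, it would keep 79.0% as target. But theta's reading stood above the 42.0% that proportion allows, so I took this as my upper bound. If target formed at a fixed pace and substrate met target to give the loss, the loss would follow the square of the charge, and the flask would keep 58.0%, my lower bound. Between them, the power of the charge that joins beta to theta is 1.14, the loss exponent n. With it I reckoned 76.9% for the flask. Theta's target may still have been climbing at its last reading, which would move this towards the upper bound.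

**The result.** The forecast gave 86% and 85%, holding that “The flask at 1 M should follow a similar absolute curve”, and its target stands above my bracket. The flask gave 75.5% of target and 86.8% of saturation.

    substrate + dissolved gas → target (k = 7.73 L mol⁻¹ min⁻¹)
    gas phase ⇌ dissolved gas, rate k2*(csat - [dissolved gas]) (kL = 0.343 min⁻¹)
    dissolved gas ⇌ dormant form (K = 6.40, k = 0.0595 min⁻¹)
    substrate + target → side product (k = 0.0255 L mol⁻¹ min⁻¹)
    dissolved gas → decomposed reagent (k = 0.0120 min⁻¹)

**The course.** By 40.0 min the flask held 1.44% substrate, 74.2% target and 24.3% side product, each side product counted twice. At 80.0 min the flask's substrate stood at 0% and its target at 75.5%, while its dissolved gas had risen to 0.0703 M and its dormant form to 0.152 M. Joined to beta, the flask's own loss gives n = 1.22. Beta's loss with my n gave 91.9% of target for the neighbour at 0.40 M, which holds 93.4%.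

(The earlier runs and the new flask are simulated for an exercise; noise was put on by code.)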